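## Structural features

The target is a ten-membered carbocycle, numbered here C1(Me)=C2–C3(OH)–C4(iPr)–C5(O-aroyl)–C6H2–C7(Me)=C8–C9H2–C10H2, with a 4-hydroxybenzoate on O5 as the only other ring. Both trisubstituted ring olefins, C1=C2 and C7=C8, are Z and sit in a 1,5-relationship across C9–C10. The three stereocentres are contiguous, C3–C4–C5, with configuration 3R,4S,5R: in the zigzag C2–C6 the C3 hydroxyl and the isopropyl group are syn, the isopropyl group and O5 are anti, and the two oxygens are 1,3-anti. Fragile points are the allylic C3 carbinol, the 1,3-diol monoester (acyl shift from O5 to O3; β-elimination while C3 is a ketone), the free phenol, and the medium ring itself (transannular closure, Cope-type reorganisation of the 1,5-diene on heating). The real difficulty is to obtain a ten-membered ring with two Z trisubstituted olefins without a medium-ring closure, and then to place three adjacent stereocentres on a flexible ring that has no resident chirality. The key step uses the fact that C6–C7=C8–C9–C10–C1=C2–C3 is the intact eight-membered ring of the isoprene dimer, cut only between C3 and C6, while C4–C5 is a two-carbon ketene unit. Fusing that unit across C3–C6 as a cyclobutanone (eight- plus four-membered ring, bicyclo[6.2.0]) and then breaking the shared C3–C6 bond by retro-aldol gives the ten-membered ring with oxygen on C3 and C5.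

## Logic of the disconnections

25 goes back to 24 by cutting the phenolic O–Si bond. A free phenol would quench the samarium alkoxide of the preceding step and make the aldehyde a poorer hydride donor. Nothing is gained in the skeleton. The forward desilylation must be buffered so that the aroyl group does not move from O5 to O3.

24 goes back to 20 and 22 by removing the hydride on C3 and the acyl–O5 bond together (Evans–Tishchenko transform). One operation sets C3 relative to C5 and puts the ester on O5 only, so the two hydroxyls never need to be told apart. The gain is one stereocentre and the whole aryl ester. The demand is that intramolecular hydride delivery to the C3 enone carbonyl outruns retro-aldol opening at C4–C5.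

22 goes back to 21 by cutting the O–Si bond, a routine phenol protection.

20 goes back to 19 by removing the hydride on C5. In 19 the C4 centre lies between two carbonyls and is stereolabile, so one reduction can set C4 and C5 together by dynamic kinetic resolution. The gain is the loss of all fixed stereocentres. The demand is reduction at C5 and not at the C3 enone, 4,5-anti selectivity, and the 5R sense.

19 goes back to 16 by reconnecting C3 to C6 (in the forward sense, retro-aldol cleavage of that bond). This turns the ten-membered ring into an eight-membered ring cis-fused to a cyclobutanone. The gain is that no medium ring has to be closed and both Z olefins are inherited. The demand is cleavage of C3–C6 and not C3–C4, and protonation of the resulting dienolate at C6. The silyl group in 16 is triethylsilyl, chosen over the smaller trimethylsilyl so that it survives the amine hydrochloride and the zinc reduction yet still falls to fluoride at low temperature.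

16 goes back to 14 by replacing the C4–H bond with C4–Cl. The chlorine is there only to make the ketene reactive enough. The forward dechlorination must leave the tertiary silyl ether intact.

14 goes back to 10 and 12 by cutting C3–C4 and C5–C6, a ketene [2+2] transform. The normal polarity (ketene carbonyl carbon to the nucleophilic enol-ether carbon C6) places the carbonyl on C5 and the isopropyl group on C4. The demand is closure of a congested C3–C4 bond and reaction at the enol-ether π bond only.

12 goes back to 11 by exchanging the acyl C–Cl bond for C–OH.

10 goes back to 8 by cutting the O–Si bond. The forward enolisation must occur at C6, the carbon between the carbonyl and C7=C8.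

8 goes back to 5 by moving oxygen from C3 to C1 with an allylic shift of the olefin (oxidative 1,3-transposition in the forward sense). Direct allylic oxidation of the diene would favour the carbon next to the methyl-bearing olefin terminus, so C3 is reached indirectly.

5 goes back to 2 by replacing the C2=C3 olefin and the C1 hydroxyl with the C1–C2 epoxide (selenide opening, then selenoxide elimination). Because C1 is quaternary, the elimination can only go towards C3.

2 goes back to 1 by removing the epoxide oxygen. The two olefins of 1 are equivalent, so the only demand is to stop at mono-epoxidation.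

## Other disconnections considered

Alternative 1: The cut is C3–C4, made as a ring contraction. In the forward step n-BuLi removes a proton from the propargylic O–CH2 carbon (future C3) of the thirteen-membered propargyl allyl ether A2. The α-oxy carbanion attacks C4 through the five-membered [2,3]-Wittig array, the allylic C–O bond breaks, and the ring contracts by three atoms to the cyclodecenynol A1, leaving an isopropenyl group on C4.
- In favour: the hard ring comes from a larger, easily closed ether ring. One concerted step forms a skeletal C–C bond and sets C3 and C4. C5 can be made as a single enantiomer in an acyclic precursor and pass on its configuration, so absolute control does not depend on a dynamic kinetic resolution. On stereochemical certainty this plan is the better one.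
- Against: A1 still lacks the C1 methyl group. It would have to be added across a ring alkyne with syn geometry and at the carbon remote from the carbinol.
- Against: the isopropenyl group must be hydrogenated beside two trisubstituted olefins (feasible with RhCl(PPh3)3, so roughly neutral).
- Against: the C5 silyl ether must later be exchanged for the aryl ester while O3 is masked.
- Against: a [1,2]-shift can compete, and the diastereoselectivity depends on ring conformation.
- Against: A2 needs a long linear synthesis that includes a stereodefined trisubstituted olefin.
- Comparison: on structure the two plans are equal in avoiding a direct ten-ring closure. On mechanism the sigmatropic shift creates two stereocentres where the retro-aldol creates none (better), but it leaves one olefin at the wrong oxidation level (worse). On step count it is clearly longer.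

Alternative 2: The cut is C4–C5. In the forward step SmI2 reduces the C4 bromide of the acyclic bromo keto aldehyde A4 to a samarium enolate, which adds to the tethered C5 aldehyde and closes the ten-membered ring. The aldolate then forms a hemiacetal with added 22 and passes hydride to C3, giving A3, which is identical with 24.
- In favour: ring, C4–C5 bond, all three stereocentres and the ester arise in one flask, one step from the target. In convergence and in post-cyclisation step count it is better than the chosen plan. The logic that sets C3 is the same in both (equal).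
- Against: this is a true medium-ring closure by a reversible aldol addition that is uphill for a strained ten-membered ring. It needs high dilution, at which the bimolecular Tishchenko step is slow.
- Against: the β,γ-unsaturated aldehyde of A4 is enolisable and prone to conjugation.
- Against: 22 must be withheld until the ring has closed, or it competes as the aldol acceptor.
- Against: once the bromide is reduced the enolate carries no stereochemical information, so A3 would be racemic unless a chiral ligand is found.
- Against: the 4,5-anti preference of a ten-membered aldol transition state is unproven.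
- Against: both Z trisubstituted olefins of A4 must be built by acyclic stereoselective chemistry, whereas the chosen plan buys them ready-made.

Alternative 3: The bond broken is C3–C7 of a hydroazulene. In the forward step the potassium alkoxide (KN(SiMe3)2 or KH) of the tertiary C3 alcohol in the cis-fused bicyclo[5.3.0]decene mesylate A6 undergoes Grob fragmentation. C3 becomes the enone carbonyl, the C8 mesylate leaves, C7=C8 forms, and the five- and seven-membered rings merge into the ten-membered dienone A5.
- In favour: as in the chosen plan, the ring is made by cleaving a bond shared by two smaller rings (equal). The fragmentation is concerted and stereospecific, so the anti-periplanar mesylate fixes the Z geometry of C7=C8. C4 and C5 are set on a rigid bicycle and can be carried as single enantiomers, so no dynamic kinetic resolution is needed (better on stereochemical certainty).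
- Against: A6 needs five defined stereocentres, among them a quaternary C7 and a tertiary carbinol, and three of them are destroyed in the key step.
- Against: A5 is a β-silyloxy ketone whose C4 can epimerise, or which can lose silanolate by E1cB, under the basic fragmentation conditions.
- Against: the endgame (desilylation to 20, then Evans–Tishchenko) is the same as in the chosen plan, so nothing is saved there.
- Comparison: overall it is much longer, although the mechanism carries more stereochemical information than a retro-aldol.

Key step: step 8

Assumption: 1 is used as the pure 1,5-dimethyl isomer (technical isoprene dimer containing the 1,6-dimethyl isomer is fractionated first). 11 is used as the racemate, since its stereocentre becomes the sp2 ketene carbon. Compounds 2–19 are racemic or stereolabile; absolute configuration enters at step 9.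

## Route

Step 1
Reactants: 1 (1Z,5Z)-1,5-dimethylcycloocta-1,5-diene
Product: 2 racemic cis-1,5-dimethyl-9-oxabicyclo[6.1.0]non-4-ene (epoxide across C1–C2 of the target numbering)
Conditions: mCPBA (0.8 equiv), NaHCO3, CH2Cl2, 0 °C
Reagents that add atoms: 3-chloroperoxybenzoic acid, OOC(=O)c1cccc(Cl)c1
Why: Prilezhaev epoxidation is a stereospecific syn-addition, so the cis-epoxide follows from the Z olefin. The two olefins of 1 are equivalent, so sub-stoichiometric peracid should give mainly the monoepoxide, with unreacted 1 recovered and diepoxide removed by chromatography.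

Step 2
Reactants: 2 racemic cis-1,5-dimethyl-9-oxabicyclo[6.1.0]non-4-ene
Product: 5 racemic (2Z,5Z)-1,5-dimethylcycloocta-2,5-dien-1-ol, via trans-hydroxy selenide 3 (not isolated), via selenoxide 4 (not isolated)
Conditions: (PhSe)2, NaBH4, EtOH, reflux; then THF, 30% H2O2, pyridine, 0 °C → rt
Reagents that add atoms: none
Why: Selenolate opening of the epoxide is an SN2 attack at the secondary carbon C2 with inversion, followed by oxidation and selenoxide syn-elimination. The elimination can only go towards C3 because C1 is quaternary, and ring strain in the eight-membered ring allows only the cis C2=C3 olefin. Pyridine limits epoxidation of C7=C8 by peroxyseleninic acid.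

Step 3
Reactants: 5 racemic (2Z,5Z)-1,5-dimethylcycloocta-2,5-dien-1-ol
Product: 8 (2Z,6Z)-3,7-dimethylcycloocta-2,6-dien-1-one, via tertiary chlorochromate ester 6 (not isolated), via transposed chlorochromate ester 7 (not isolated)
Conditions: pyridinium chlorochromate (2 equiv), 4 Å MS, CH2Cl2, rt
Reagents that add atoms: pyridinium chlorochromate, [O-][Cr](=O)(=O)Cl.c1cc[nH+]cc1
Why: Dauben–Babler oxidative 1,3-transposition: a suprafacial [3,3]-shift of the chromate ester carries oxygen from C1 to C3 (the carbonyl oxygen therefore comes from the reagent), and the secondary ester is oxidised to the enone with C1=C2 cis in the ring. Sieves and a short reaction time should keep C7=C8 in its β,γ position, which is not disfavoured in an eight-membered ring.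

Step 4
Reactants: 8 (2Z,6Z)-3,7-dimethylcycloocta-2,6-dien-1-one
Product: 10 triethyl{[(1E,3Z,7Z)-3,7-dimethylcycloocta-1,3,7-trien-1-yl]oxy}silane (all ring olefins cis in the ring), via lithium dienolate 9 (not isolated)
Conditions: LiN(iPr)2, THF, −78 °C; Et3SiCl, −78 → 0 °C
Reagents that add atoms: chlorotriethylsilane, CC[Si](Cl)(CC)CC
Why: Kinetic enolisation removes a proton from C6, the methylene flanked by the carbonyl and C7=C8 and so the most acidic and accessible site, and the cross-conjugated enolate is silylated on oxygen. The product is kept at or below room temperature, where electrocyclisation of the cyclooctatriene is negligible.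

Step 5
Reactants: 11 2-chloro-3-methylbutanoic acid (racemic)
Product: 12 2-chloro-3-methylbutanoyl chloride
Conditions: (COCl)2, cat. DMF, CH2Cl2, 0 °C → rt
Reagents that add atoms: oxalyl chloride, O=C(Cl)C(=O)Cl
Why: Standard acid chloride formation through the chloroiminium (Vilsmeier-type) activator; the α-chloro centre needs no control.

Step 6
Reactants: 10 triethyl{[(1E,3Z,7Z)-3,7-dimethylcycloocta-1,3,7-trien-1-yl]oxy}silane; 12 2-chloro-3-methylbutanoyl chloride
Product: 14 racemic cis-fused (2Z,6Z)-10-chloro-3,7-dimethyl-10-(propan-2-yl)-1-[(triethylsilyl)oxy]bicyclo[6.2.0]deca-2,6-dien-9-one (C4 epimers of the target numbering), via chloro(isopropyl)ketene 13 (not isolated)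
Conditions: Et3N (slow addition), hexane, 0 °C → rt
Reagents that add atoms: none
Why: Thermal [2+2] cycloaddition of an alkylchloroketene, made in situ by dehydrochlorination, to the silyl enol ether, the most electron-rich π bond of 10. The ketene carbonyl carbon (C5) bonds to the nucleophilic C6 and the CCl(iPr) carbon (C4) to the siloxy carbon C3, suprafacially on the enol ether, so the fusion is cis. Either C4 epimer serves.

Step 7
Reactants: 14 racemic cis-fused (2Z,6Z)-10-chloro-3,7-dimethyl-10-(propan-2-yl)-1-[(triethylsilyl)oxy]bicyclo[6.2.0]deca-2,6-dien-9-one
Product: 16 racemic cis-fused (2Z,6Z)-3,7-dimethyl-10-(propan-2-yl)-1-[(triethylsilyl)oxy]bicyclo[6.2.0]deca-2,6-dien-9-one, via zinc enolate 15 (not isolated)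
Conditions: Zn dust, NH4Cl, MeOH, 0 °C → rt
Reagents that add atoms: none
Why: Zinc reduces the α-chloro cyclobutanone to its zinc enolate, which is protonated at C4. The near-neutral medium leaves the tertiary triethylsilyl ether in place, and the C4 configuration is immaterial because it is erased in step 8.

Step 8
Reactants: 16 racemic cis-fused (2Z,6Z)-3,7-dimethyl-10-(propan-2-yl)-1-[(triethylsilyl)oxy]bicyclo[6.2.0]deca-2,6-dien-9-one
Product: 19 (2Z,6Z)-3,7-dimethyl-10-(propan-2-yl)cyclodeca-2,6-diene-1,9-dione, via cyclobutanolate 17 (not isolated), via ten-ring C5 enolate 18 (not isolated)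
Conditions: Bu4NF (1.1 equiv), THF, −78 → 0 °C; AcOH, pH 7 buffer
Reagents that add atoms: none
Why: Fluoride removes the silyl group from O3 to give the cyclobutanolate 17, whose oxygen is β to the C5 carbonyl; retro-aldol cleavage of the ring-fusion bond C3–C6 makes C3 the enone carbonyl and releases C6 as the carbon end of the C5 enolate 18, driven by relief of four-ring strain. The closest known reaction type is the two-carbon ring expansion of cyclic silyl enol ethers through haloketene [2+2] adducts, in which the dechlorinated 3-siloxycyclobutanone is opened to the cycloalkane-1,3-dione. No ring is closed by bond formation: the ten-membered ring appears because the bond shared by the eight- and four-membered rings disappears, so the entropic and transannular cost of a medium-ring closure is avoided. No stereocentre is created; C3 and C6 lose theirs and C4 becomes stereolabile between two carbonyls, which is what allows the dynamic kinetic resolution of step 9. The selectivity needed is cleavage of C3–C6 and not C3–C4, and the substrate secures it because the carbanion developing at C6 is both an enolate and allylic to C7=C8 (a dienolate), whereas cleavage towards C4 would give a more substituted, non-conjugated enolate; in the tub-shaped eight-membered ring the C3–C6 bond can also align with the C7=C8 π system. The dienolate should take its proton at C6 (α-protonation, from the water of the fluoride reagent and from the acidic C4–H of product already formed), which leaves C7=C8 in place and Z. The medium then holds the product as its C4 diketonate, which protects C6 and the enone from further enolisation until the buffered quench. Both Z olefins are spectators carried from 1, and the low temperature is meant to suppress transannular Michael addition of C6 to C1.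

Step 9
Reactants: 19 (2Z,6Z)-3,7-dimethyl-10-(propan-2-yl)cyclodeca-2,6-diene-1,9-dione
Product: 20 (2Z,6Z,9R,10R)-9-hydroxy-3,7-dimethyl-10-(propan-2-yl)cyclodeca-2,6-dien-1-one (4R,5R in the target numbering; OH and isopropyl anti)
Conditions: RuCl(TsDPEN)(p-cymene) (2 mol %, enantiomer giving the 5R carbinol), HCO2H/Et3N (5:2), CH2Cl2, rt, stopped at mono-reduction
Reagents that add atoms: none
Why: Noyori–Ikariya asymmetric transfer hydrogenation with dynamic kinetic resolution of a 2-alkyl-1,3-diketone: C4 racemises through the enol in the amine–formic acid medium while the ruthenium hydride reduces the non-conjugated, more electrophilic C5 ketone of the faster-reacting enantiomer. The 4,5-anti product is the one expected from Felkin–Anh delivery anti to the C3 acyl substituent. Both ligand hands are available, and one calibration run settles which gives the 5R carbinol.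

Step 10
Reactants: 21 4-hydroxybenzaldehyde
Product: 22 4-[(tert-butyldimethylsilyl)oxy]benzaldehyde
Conditions: TBSCl, imidazole, DMF, rt
Reagents that add atoms: tert-butylchlorodimethylsilane, CC(C)(C)[Si](C)(C)Cl
Why: Routine imidazole-mediated silylation of a phenol; the silyl ether keeps the phenol from protonating the samarium alkoxide in step 11.

Step 11
Reactants: 20 (2Z,6Z,9R,10R)-9-hydroxy-3,7-dimethyl-10-(propan-2-yl)cyclodeca-2,6-dien-1-one; 22 4-[(tert-butyldimethylsilyl)oxy]benzaldehyde
Product: 24 (1R,3Z,7Z,9R,10S)-9-hydroxy-3,7-dimethyl-10-(propan-2-yl)cyclodeca-3,7-dien-1-yl 4-[(tert-butyldimethylsilyl)oxy]benzoate, via samarium hemiacetal alkoxide 23 (not isolated)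
Conditions: SmI2 (0.3 equiv), 22 (5 equiv), THF, −10 °C
Reagents that add atoms: none
Why: Evans–Tishchenko reduction: the C5 hydroxyl adds to the aldehyde, and the trivalent samarium alkoxide of the hemiacetal passes its carbinol hydride to the C3 enone carbonyl through a samarium-bridged, chair-like six-membered transition state. The hydride therefore arrives on the face of C3 syn to O5, the new hydroxyl is 1,3-anti to O5 (3R), and the hemiacetal carbon becomes the ester carbonyl on O5.

Step 12
Reactants: 24 (1R,3Z,7Z,9R,10S)-9-hydroxy-3,7-dimethyl-10-(propan-2-yl)cyclodeca-3,7-dien-1-yl 4-[(tert-butyldimethylsilyl)oxy]benzoate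
Product: 25 (1R,3Z,7Z,9R,10S)-9-hydroxy-3,7-dimethyl-10-(propan-2-yl)cyclodeca-3,7-dien-1-yl 4-hydroxybenzoate (CNP0249141.4; 3R,4S,5R in the target numbering)
Conditions: Bu4NF, AcOH (1:1), THF, 0 °C
Reagents that add atoms: none
Why: Fluoride cleaves the aryl silyl ether far faster than it attacks the ester. The acetic acid buffer keeps the medium from becoming basic enough for the aroyl group to shift from O5 to O3.

## Compound list

1 | (1Z,5Z)-1,5-dimethylcycloocta-1,5-diene | C/C1=C/CC/C(C)=C\CC1 | starting material
2 | racemic cis-1,5-dimethyl-9-oxabicyclo[6.1.0]non-4-ene | C[C@@]12CC/C=C(C)\CC[C@@H]1O2 | intermediate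
3 | racemic trans-(4Z)-1,5-dimethyl-8-(phenylselanyl)cyclooct-4-en-1-ol | C[C@@]1(O)CC/C=C(C)\CC[C@H]1[Se]c2ccccc2 | intermediate (not isolated)
4 | selenoxide of 3 (mixture at selenium) | C[C@@]1(O)CC/C=C(C)\CC[C@H]1[Se](=O)c2ccccc2 | intermediate (not isolated)
5 | racemic (2Z,5Z)-1,5-dimethylcycloocta-2,5-dien-1-ol | CC1(O)/C=C\C/C(C)=C\CC1 | intermediate
6 | chlorochromate ester of 5 (O on C1) | CC1(O[Cr](=O)(=O)Cl)/C=C\C/C(C)=C\CC1 | intermediate (not isolated)
7 | transposed chlorochromate ester (O on C3) | C/C1=C/C(O[Cr](=O)(=O)Cl)C/C(C)=C\CC1 | intermediate (not isolated)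
8 | (2Z,6Z)-3,7-dimethylcycloocta-2,6-dien-1-one | C/C1=C/C(=O)C/C(C)=C\CC1 | intermediate
9 | lithium (1E,3Z,7Z)-3,7-dimethylcycloocta-1,3,7-trien-1-olate | [Li+].C/C1=C/C([O-])=C\C(C)=C/CC1 | intermediate (not isolated)
10 | triethyl{[(1E,3Z,7Z)-3,7-dimethylcycloocta-1,3,7-trien-1-yl]oxy}silane | C/C1=C/C(O[Si](CC)(CC)CC)=C\C(C)=C/CC1 | intermediate
11 | 2-chloro-3-methylbutanoic acid (racemic) | CC(C)C(Cl)C(=O)O | starting material
12 | 2-chloro-3-methylbutanoyl chloride | CC(C)C(Cl)C(=O)Cl | intermediate
13 | chloro(isopropyl)ketene (2-chloro-3-methylbut-1-en-1-one) | CC(C)C(Cl)=C=O | intermediate (not isolated)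
14 | racemic cis-fused (2Z,6Z)-10-chloro-3,7-dimethyl-10-(propan-2-yl)-1-[(triethylsilyl)oxy]bicyclo[6.2.0]deca-2,6-dien-9-one (C10 epimers) | C/C1=C/[C@@]2(O[Si](CC)(CC)CC)C(Cl)(C(C)C)C(=O)[C@H]2/C(C)=C\CC1 | intermediate
15 | chlorozinc enolate of the dechlorinated cyclobutanone | C/C1=C/[C@@]2(O[Si](CC)(CC)CC)C(C(C)C)=C(O[Zn]Cl)[C@H]2/C(C)=C\CC1 | intermediate (not isolated)
16 | racemic cis-fused (2Z,6Z)-3,7-dimethyl-10-(propan-2-yl)-1-[(triethylsilyl)oxy]bicyclo[6.2.0]deca-2,6-dien-9-one (isopropyl drawn cis to the siloxy group; the epimer serves equally) | C/C1=C/[C@@]2(O[Si](CC)(CC)CC)[C@H](C(C)C)C(=O)[C@H]2/C(C)=C\CC1 | intermediate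
17 | tetrabutylammonium cyclobutanolate of 16 | C/C1=C/[C@@]2([O-])[C@H](C(C)C)C(=O)[C@H]2/C(C)=C\CC1.CCCC[N+](CCCC)(CCCC)CCCC | intermediate (not isolated)
18 | tetrabutylammonium C5 enolate of the ten-membered dione | C/C1=C/C(=O)C(C(C)C)C([O-])=C/C(C)=C\CC1.CCCC[N+](CCCC)(CCCC)CCCC | intermediate (not isolated)
19 | (2Z,6Z)-3,7-dimethyl-10-(propan-2-yl)cyclodeca-2,6-diene-1,9-dione (C10 stereolabile) | C/C1=C/C(=O)C(C(C)C)C(=O)C/C(C)=C\CC1 | intermediate
20 | (2Z,6Z,9R,10R)-9-hydroxy-3,7-dimethyl-10-(propan-2-yl)cyclodeca-2,6-dien-1-one | C/C1=C/C(=O)[C@H](C(C)C)[C@H](O)C/C(C)=C\CC1 | intermediate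
21 | 4-hydroxybenzaldehyde | O=Cc1ccc(O)cc1 | starting material
22 | 4-[(tert-butyldimethylsilyl)oxy]benzaldehyde | O=Cc1ccc(O[Si](C)(C)C(C)(C)C)cc1 | intermediate
23 | diiodosamarium alkoxide of the C5 hemiacetal of 20 with 22 | C/C1=C/C(=O)[C@H](C(C)C)[C@H](OC(O[Sm](I)I)c2ccc(O[Si](C)(C)C(C)(C)C)cc2)C/C(C)=C\CC1 | intermediate (not isolated)
24 | (1R,3Z,7Z,9R,10S)-9-hydroxy-3,7-dimethyl-10-(propan-2-yl)cyclodeca-3,7-dien-1-yl 4-[(tert-butyldimethylsilyl)oxy]benzoate | C/C1=C/[C@@H](O)[C@H](C(C)C)[C@H](OC(=O)c2ccc(O[Si](C)(C)C(C)(C)C)cc2)C/C(C)=C\CC1 | intermediate
25 | (1R,3Z,7Z,9R,10S)-9-hydroxy-3,7-dimethyl-10-(propan-2-yl)cyclodeca-3,7-dien-1-yl 4-hydroxybenzoate | C/C1=C/[C@@H](O)[C@H](C(C)C)[C@H](OC(=O)c2ccc(O)cc2)C/C(C)=C\CC1 | target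

## Step count and least certain steps

Total: 12 steps. Longest linear sequence: 10 steps (1, 2, 3, 4, 6, 7, 8, 9, 11, 12). Steps 5 and 10 prepare 12 and 22.

**Step 8 (key step).**
- Risk: the cyclobutanolate may cleave towards C4 instead of C6. After ring opening, the unbuffered anions in the ten-membered ring may also protonate at C8 (moving C7=C8 into conjugation), close transannularly from C6 onto C1, or let the enone geometry drift through its dienolate. All of these follow from handling a naked alkoxide and enolate in a medium ring.
- Fallback: set out from 16 and avoid any anion. HF·pyridine in THF/pyridine at 0 °C (or aqueous acetic acid in isopropanol) would liberate the neutral cis-fused (2Z,6Z)-1-hydroxy-3,7-dimethyl-10-(propan-2-yl)bicyclo[6.2.0]deca-2,6-dien-9-one F1. This would open by acid-catalysed retro-aldol through the C5 dienol, with the same electronic preference for the C3–C6 bond, and return to the route at 19. If the isopropyl group itself were to misdirect the cleavage, the isopropyl-free sequence described under step 6 offers the parent substrate of the known ring expansion.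

**Step 6.**
- Risk: closure of the congested C3–C4 bond (siloxy-bearing carbon to the chloro-isopropyl carbon) may fail. The intermediate would then collapse by silyl transfer to a C6-acylated dienone, and the hindered ketene would oligomerise.
- Fallback: set out from 10 and use dichloroketene (Cl2CHCOCl, Et3N, hexane). This should give cis-fused (2Z,6Z)-10,10-dichloro-3,7-dimethyl-1-[(triethylsilyl)oxy]bicyclo[6.2.0]deca-2,6-dien-9-one F2. Zn dust/NH4Cl/MeOH would give cis-fused (2Z,6Z)-3,7-dimethyl-1-[(triethylsilyl)oxy]bicyclo[6.2.0]deca-2,6-dien-9-one F3. Bu4NF in THF would open it to (2Z,6Z)-3,7-dimethylcyclodeca-2,6-diene-1,9-dione F4. The isopropyl group would then be added by Knoevenagel condensation with acetone (L-proline) to (2Z,6Z)-3,7-dimethyl-10-(propan-2-ylidene)cyclodeca-2,6-diene-1,9-dione F5, reduced in the same flask by Hantzsch ester, rejoining the route at 19.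

**Step 9.**
- Risk: poor discrimination, seen as further reduction at the C3 enone carbonyl, or a low anti/syn preference if the ring conformation overrides the Felkin–Anh bias.
- Fallback: set out from 19 and move the control from a small-molecule catalyst to an enzyme active site. A ketoreductase-mediated dynamic reductive kinetic resolution (NADP+, glucose, glucose dehydrogenase, pH 7 buffer with DMSO), with an enzyme chosen from a panel for the 4R,5R isomer, returns to the route at 20. No new compound is made.

**Step 11.**
- Risk: hemiacetal formation and hydride transfer may be slow with the electron-rich, bulky aldehyde at a carbinol next to the isopropyl-bearing carbon. The samarium aldolate could then open the strained ring by retro-aldol cleavage of C4–C5 or epimerise C4, and the ring may not reach the chair-like array needed for 1,3-anti delivery.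
- Fallback: set out from 20 and separate reduction from esterification.
  - Evans–Tishchenko reduction with acetaldehyde (SmI2 cat., THF, −10 °C), the smallest and fastest donor, would give the C5 acetate with free 3R carbinol, (3Z,7Z)-9-hydroxy-3,7-dimethyl-10-(propan-2-yl)cyclodeca-3,7-dien-1-yl acetate F6.
  - Et3SiOTf/2,6-lutidine at −78 °C would give its O3 triethylsilyl ether F7.
  - iBu2AlH in CH2Cl2 at −78 °C would remove the acetate to give the C5 alcohol, (3Z,7Z)-3,7-dimethyl-10-(propan-2-yl)-9-[(triethylsilyl)oxy]cyclodeca-3,7-dien-1-ol F8.
  - Pinnick oxidation of 22 (NaClO2, NaH2PO4, 2-methylbut-2-ene) would give 4-[(tert-butyldimethylsilyl)oxy]benzoic acid F9.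
  - Steglich esterification of F8 with F9 (DCC, DMAP, CH2Cl2, 0 °C) would give the bis-silyl ester F10.
  - HF·pyridine in THF/pyridine would remove both silyl groups and rejoin the route at 25.

**Step 3.**
- Risk: acid-promoted migration of C7=C8 into conjugation or of C1=C2 out of it, and over-oxidation at the doubly allylic C6 methylene by hexavalent chromium.
- Fallback: set out from 5 and separate transposition from oxidation. Ph3SiOReO3 (catalytic, Et2O, −30 °C) would move the hydroxyl by 1,3-transposition to the thermodynamically preferred secondary allylic alcohol, (2Z,6Z)-3,7-dimethylcycloocta-2,6-dien-1-ol F11. MnO2 in CH2Cl2 would then oxidise it under neutral conditions, returning to the route at 8.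

## Further compounds

F1 | step 8 | racemic cis-fused (2Z,6Z)-1-hydroxy-3,7-dimethyl-10-(propan-2-yl)bicyclo[6.2.0]deca-2,6-dien-9-one | C/C1=C/[C@@]2(O)[C@H](C(C)C)C(=O)[C@H]2/C(C)=C\CC1
F2 | step 6 | racemic cis-fused (2Z,6Z)-10,10-dichloro-3,7-dimethyl-1-[(triethylsilyl)oxy]bicyclo[6.2.0]deca-2,6-dien-9-one | C/C1=C/[C@@]2(O[Si](CC)(CC)CC)C(Cl)(Cl)C(=O)[C@H]2/C(C)=C\CC1
F3 | step 6 | racemic cis-fused (2Z,6Z)-3,7-dimethyl-1-[(triethylsilyl)oxy]bicyclo[6.2.0]deca-2,6-dien-9-one | C/C1=C/[C@@]2(O[Si](CC)(CC)CC)CC(=O)[C@H]2/C(C)=C\CC1
F4 | step 6 | (2Z,6Z)-3,7-dimethylcyclodeca-2,6-diene-1,9-dione | C/C1=C/C(=O)CC(=O)C/C(C)=C\CC1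
F5 | step 6 | (2Z,6Z)-3,7-dimethyl-10-(propan-2-ylidene)cyclodeca-2,6-diene-1,9-dione | C/C1=C/C(=O)C(=C(C)C)C(=O)C/C(C)=C\CC1
F0 | step 9 | none | none
F6 | step 11 | (3Z,7Z)-9-hydroxy-3,7-dimethyl-10-(propan-2-yl)cyclodeca-3,7-dien-1-yl acetate, configuration at C3, C4, C5 as in 25 | C/C1=C/[C@@H](O)[C@H](C(C)C)[C@H](OC(C)=O)C/C(C)=C\CC1
F7 | step 11 | (3Z,7Z)-3,7-dimethyl-10-(propan-2-yl)-9-[(triethylsilyl)oxy]cyclodeca-3,7-dien-1-yl acetate, configuration as in 25 | C/C1=C/[C@@H](O[Si](CC)(CC)CC)[C@H](C(C)C)[C@H](OC(C)=O)C/C(C)=C\CC1
F8 | step 11 | (3Z,7Z)-3,7-dimethyl-10-(propan-2-yl)-9-[(triethylsilyl)oxy]cyclodeca-3,7-dien-1-ol, configuration as in 25 | C/C1=C/[C@@H](O[Si](CC)(CC)CC)[C@H](C(C)C)[C@H](O)C/C(C)=C\CC1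
F9 | step 11 | 4-[(tert-butyldimethylsilyl)oxy]benzoic acid | OC(=O)c1ccc(O[Si](C)(C)C(C)(C)C)cc1
F10 | step 11 | (3Z,7Z)-3,7-dimethyl-10-(propan-2-yl)-9-[(triethylsilyl)oxy]cyclodeca-3,7-dien-1-yl 4-[(tert-butyldimethylsilyl)oxy]benzoate, configuration as in 25 | C/C1=C/[C@@H](O[Si](CC)(CC)CC)[C@H](C(C)C)[C@H](OC(=O)c2ccc(O[Si](C)(C)C(C)(C)C)cc2)C/C(C)=C\CC1
F11 | step 3 | racemic (2Z,6Z)-3,7-dimethylcycloocta-2,6-dien-1-ol | C/C1=C/C(O)C/C(C)=C\CC1
A1 | alternative 1 | ten-membered cyclodec-6-en-2-yn-1-ol with C1≡C2 alkyne, C3 carbinol, C4 prop-1-en-2-yl, C5 tert-butyldimethylsilyl ether and Z C7=C8 (target numbering; configuration at C3, C4, C5 as in 25) | C1#C[C@@H](O)[C@H](C(C)=C)[C@H](O[Si](C)(C)C(C)(C)C)C/C(C)=C\CC1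
A2 | alternative 1 | thirteen-membered propargyl allyl ether (O between the future C3 methylene and the allylic methylene; E allylic olefin, Z C7=C8, C5 tert-butyldimethylsilyl ether) | C1#CCOC/C(C)=C/[C@H](O[Si](C)(C)C(C)(C)C)C/C(C)=C\CC1
A3 | alternative 2 | O-silylated target, identical with 24 | C/C1=C/[C@@H](O)[C@H](C(C)C)[C@H](OC(=O)c2ccc(O[Si](C)(C)C(C)(C)C)cc2)C/C(C)=C\CC1
A4 | alternative 2 | (3Z,7Z)-10-bromo-3,7,11-trimethyl-9-oxododeca-3,7-dienal (racemic at the bromide) | O=CC/C(C)=C\CC/C(C)=C\C(=O)C(Br)C(C)C
A5 | alternative 3 | (2Z,6Z,9R,10R)-9-[(tert-butyldimethylsilyl)oxy]-3,7-dimethyl-10-(propan-2-yl)cyclodeca-2,6-dien-1-one | C/C1=C/C(=O)[C@H](C(C)C)[C@H](O[Si](C)(C)C(C)(C)C)C/C(C)=C\CC1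
A6 | alternative 3 | cis-fused bicyclo[5.3.0]dec-1-ene (target numbering) with tertiary C3 hydroxyl, C4 isopropyl, C5 tert-butyldimethylsilyl ether, angular C7 methyl and C8 mesylate anti-periplanar to C3–C7 | CC1=C[C@]2(O)[C@H](C(C)C)[C@H](O[Si](C)(C)C(C)(C)C)C[C@]2(C)[C@H](OS(C)(=O)=O)CC1
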